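**Retrosynthetic overview**
1. C8–OOH: SN2 displacement (inversion) of an (8R)-allylic mesylate by H2O2. The (8R)-carbinol comes from CBS reduction of a macrocyclic 2-methylidene ketone, and the phenol is unmasked last.
2. C1 ester: Steglich acylation of the C1 carbinol with silyl-protected p-coumaric acid, made by a Heck reaction of silylated 4-iodophenol with acrylic acid.
3. Key disconnection C9–C10: hydrogen-atom transfer from an iron hydride to a methallyl group gives the tertiary C10 radical, which closes the 11-membered carbocycle onto a 2-silyloxy enone. The ring and the gem-dimethyl quaternary carbon form together.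
4. Acyclic precursor: C5–C6 by alkylation of the dienolate of biacetyl mono-silyl enol ether with a (Z)-allylic bromide. C2–C3 by opening an (R)-epoxide (from (R)-epichlorohydrin) with a (Z)-alkenyllithium (from but-2-yn-1-ol).
5. Ring order: the cycloundecene is the only ring formed (step 7); the arene is bought.

Assumption: the SMILES is read as (1R,3Z,8S)-8-hydroperoxy-3,10,10-trimethyl-7-methylidenecycloundec-3-en-1-yl (2E)-3-(4-hydroxyphenyl)prop-2-enoate, and this ring numbering is used for every macrocycle below.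

**Route**

Step 1
Reactants: 1 but-2-yn-1-ol
Product: 3 (2Z)-3-iodobut-2-en-1-ol, via cyclic sodium vinylalanate 2 (not isolated)
Conditions: NaAlH2(OCH2CH2OMe)2 (1.5 equiv), THF, 0 °C to rt; then I2 (1.5 equiv), −78 to 0 °C; aq. KNaC4H4O6 work-up
Reagents that add atoms: iodine II; NaAlH2(OCH2CH2OMe)2 [Na+].[AlH2-](OCCOC)OCCOC (its atoms stay in intermediate 2 only)
Why: Hydroxyl-directed trans-hydroalumination of the propargylic alcohol puts aluminium on C3 in a five-membered alanate, and iodinolysis with retention gives the (Z)-vinyl iodide (hydroalumination–iodination), which fixes the later C3=C4 Z geometry.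

Step 2
Reactants: 4 (2R)-2-(chloromethyl)oxirane [(R)-epichlorohydrin]; 5 isopropenylmagnesium bromide CH2=C(CH3)MgBr
Product: 7 (2R)-2-(2-methylprop-2-en-1-yl)oxirane, via chlorohydrin 6 (not isolated)
Conditions: 5 (1.2 equiv), CuI (10 mol%), THF, −40 to 0 °C, H2O quench; crude 6, NaOH (powder), Et2O, rt
Reagents that add atoms: none
Why: CuI-catalysed Grignard opening of the epoxide at its CH2 terminus, then base-induced 3-exo-tet closure onto the CH2Cl carbon (intramolecular Williamson reaction), moves the oxirane without touching the stereocentre, so (R)-4 gives (R)-7.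

Step 3
Reactants: 3 (2Z)-3-iodobut-2-en-1-ol; 7 (2R)-2-(2-methylprop-2-en-1-yl)oxirane
Product: 9 (2Z,5R)-3,7-dimethylocta-2,7-diene-1,5-diol, via dilithio alkenyl alkoxide 8 (not isolated)
Conditions: 3 (1.25 equiv), n-BuLi (1.25 equiv) then t-BuLi (2.5 equiv), Et2O, −78 °C; 7 (1.0 equiv) then BF3·OEt2 (promoter, 2.5 equiv), −78 °C; H2O quench
Reagents that add atoms: n-BuLi [Li]CCCC; t-BuLi [Li]C(C)(C)C (lithium stays in intermediate 8 only)
Why: Iodine–lithium exchange with retention of the Z geometry gives alkenyllithium 8, which opens the BF3-activated epoxide at its CH2 terminus (Lewis-acid-promoted SN2 epoxide opening), so the C1 carbinol keeps the R configuration brought in by 7.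

Step 4
Reactants: 9 (2Z,5R)-3,7-dimethylocta-2,7-diene-1,5-diol
Product: 11 {[(4R,6Z)-8-bromo-2,6-dimethylocta-1,6-dien-4-yl]oxy}(triethyl)silane, via bromo alcohol 10 (not isolated)
Conditions: CBr4 (1.1 equiv), PPh3 (1.1 equiv), CH2Cl2, −40 °C; then 2,6-lutidine (2.5 equiv), Et3SiOTf (1.3 equiv), −78 to −40 °C
Reagents that add atoms: tetrabromomethane BrC(Br)(Br)Br; triethylsilyl trifluoromethanesulfonate CC[Si](CC)(CC)OS(=O)(=O)C(F)(F)F
Why: The Appel reaction brominates the primary allylic alcohol much faster than the hindered secondary one and keeps the Z olefin, and the secondary hydroxyl is silylated in the same pot so it cannot cyclise onto the allylic bromide.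

Step 5
Reactants: 12 butane-2,3-dione (biacetyl)
Product: 13 3-[(tert-butyldimethylsilyl)oxy]but-3-en-2-one
Conditions: 12 (1.5 equiv), TBSOTf (1.0 equiv), Et3N (1.2 equiv), CH2Cl2, −78 to 0 °C
Reagents that add atoms: tert-butyldimethylsilyl trifluoromethanesulfonate CC(C)(C)[Si](C)(C)OS(=O)(=O)C(F)(F)F
Why: Soft enolisation and O-silylation of one carbonyl (silyl enol ether formation), with the diketone in excess to suppress bis-silylation.

Step 6
Reactants: 13 3-[(tert-butyldimethylsilyl)oxy]but-3-en-2-one; 11 {[(4R,6Z)-8-bromo-2,6-dimethylocta-1,6-dien-4-yl]oxy}(triethyl)silane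
Product: 15 (6Z,9R)-2-[(tert-butyldimethylsilyl)oxy]-7,11-dimethyl-9-[(triethylsilyl)oxy]dodeca-1,6,11-trien-3-one, via lithium dienolate 14 (not isolated)
Conditions: 13 (1.3 equiv), LiN(iPr)2 (1.3 equiv), THF, −78 °C; then 11 (1.0 equiv), DMPU, −78 to −30 °C
Reagents that add atoms: LiN(iPr)2 [Li]N(C(C)C)C(C)C (lithium stays in intermediate 14 only)
Why: Kinetic deprotonation of the only enolisable position (the methyl group) gives a dienolate that is C-alkylated by the primary allylic bromide (SN2 enolate alkylation), leaving the Z olefin and the stereocentre untouched.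

Step 7
Reactants: 15 (6Z,9R)-2-[(tert-butyldimethylsilyl)oxy]-7,11-dimethyl-9-[(triethylsilyl)oxy]dodeca-1,6,11-trien-3-one
Product: 16 (1R,3Z)-8-[(tert-butyldimethylsilyl)oxy]-3,10,10-trimethyl-1-[(triethylsilyl)oxy]cycloundec-3-en-7-one (both C8 epimers)
Conditions: Fe(acac)3 (0.5 equiv), PhSiH3 (3 equiv), EtOH/HOCH2CH2OH 9:1, 60 °C, argon, syringe-pump addition of 15 over 10 h to 2 mM
Reagents that add atoms: none
Why: Proposed new method: a macrocyclic (11-endo) version of the iron-hydride HAT reductive olefin coupling (MHAT Giese reaction), in which the iron hydride made from Fe(acac)3 and PhSiH3 transfers H• to the electron-rich 1,1-disubstituted olefin faster than to the trisubstituted one, the nucleophilic tertiary C10 radical adds irreversibly to the unsubstituted terminus of the captodative 2-silyloxy enone to forge C9–C10, the quaternary carbon and the ring in one event, and reduction/protonation of the resulting α-oxy-α-keto radical gives both C8 epimers (C8 is reset in steps 9 and 13, C1 is untouched); the closest known reactions are the intermolecular Fe(acac)3/PhSiH3 olefin–enone coupling and tin-hydride radical macrocyclisations onto enones.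

Step 8
Reactants: 16 (1R,3Z)-8-[(tert-butyldimethylsilyl)oxy]-3,10,10-trimethyl-1-[(triethylsilyl)oxy]cycloundec-3-en-7-one
Product: 18 (1R,3Z)-3,10,10-trimethyl-7-methylidenecycloundec-3-ene-1,8-diol (both C8 epimers), via bis-silyl ether 17 (not isolated)
Conditions: Ph3PCH3Br (3 equiv), KOtBu (2.8 equiv), THF, 0 to 40 °C; then Bu4NF (5 equiv), THF, rt
Reagents that add atoms: methyltriphenylphosphonium bromide C[P+](c1ccccc1)(c1ccccc1)c1ccccc1.[Br-]
Why: Wittig methylenation of the C7 ketone installs the exocyclic olefin, and fluoride then cleaves both silyl ethers in the same pot.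

Step 9
Reactants: 18 (1R,3Z)-3,10,10-trimethyl-7-methylidenecycloundec-3-ene-1,8-diol
Product: 19 (1R,3Z)-1-hydroxy-3,10,10-trimethyl-7-methylidenecycloundec-3-en-8-one
Conditions: activated MnO2 (20 equiv), CH2Cl2, rt
Reagents that add atoms: none
Why: MnO2 oxidises only the allylic C8 carbinol and leaves the homoallylic C1 carbinol, so both C8 epimers converge on one 2-methylidene ketone.

Step 10
Reactants: 20 4-iodophenol
Product: 21 tert-butyl(4-iodophenoxy)dimethylsilane
Conditions: TBSCl (1.2 equiv), imidazole (2 equiv), DMF, rt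
Reagents that add atoms: tert-butyldimethylsilyl chloride CC(C)(C)[Si](C)(C)Cl
Why: Imidazole-promoted O-silylation protects the phenol so that it survives the later mesylation.

Step 11
Reactants: 21 tert-butyl(4-iodophenoxy)dimethylsilane; 22 acrylic acid
Product: 23 (2E)-3-{4-[(tert-butyldimethylsilyl)oxy]phenyl}prop-2-enoic acid
Conditions: Pd(OAc)2 (3 mol%), P(o-tol)3 (6 mol%), Et3N (3 equiv), MeCN, 80 °C; citric acid work-up
Reagents that add atoms: none
Why: Mizoroki–Heck reaction, in which syn-carbopalladation and syn-β-hydride elimination give the (E)-cinnamic acid.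

Step 12
Reactants: 19 (1R,3Z)-1-hydroxy-3,10,10-trimethyl-7-methylidenecycloundec-3-en-8-one; 23 (2E)-3-{4-[(tert-butyldimethylsilyl)oxy]phenyl}prop-2-enoic acid
Product: 24 (1R,3Z)-3,10,10-trimethyl-7-methylidene-8-oxocycloundec-3-en-1-yl (2E)-3-{4-[(tert-butyldimethylsilyl)oxy]phenyl}prop-2-enoate
Conditions: DCC (1.3 equiv), DMAP (0.1 equiv), CH2Cl2, 0 °C to rt
Reagents that add atoms: none
Why: Steglich esterification acylates the only free hydroxyl without breaking the C1–O bond, so C1 stays R, while C8 is masked as the ketone.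

Step 13
Reactants: 24 (1R,3Z)-3,10,10-trimethyl-7-methylidene-8-oxocycloundec-3-en-1-yl (2E)-3-{4-[(tert-butyldimethylsilyl)oxy]phenyl}prop-2-enoate
Product: 25 (1R,3Z,8R)-8-hydroxy-3,10,10-trimethyl-7-methylidenecycloundec-3-en-1-yl (2E)-3-{4-[(tert-butyldimethylsilyl)oxy]phenyl}prop-2-enoate
Conditions: (S)-2-methyl-CBS-oxazaborolidine (0.5 equiv), catecholborane (2 equiv), toluene, −78 °C; MeOH then pH 7 buffer
Reagents that add atoms: none
Why: Corey–Bakshi–Shibata reduction, in which the (S)-oxazaborolidine binds the ketone with the sp2 C7 arm as the large group and delivers hydride 1,2 to give the (8R)-alcohol under reagent control.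

Step 14
Reactants: 25 (1R,3Z,8R)-8-hydroxy-3,10,10-trimethyl-7-methylidenecycloundec-3-en-1-yl (2E)-3-{4-[(tert-butyldimethylsilyl)oxy]phenyl}prop-2-enoate
Product: 27 (1R,3Z,8S)-8-hydroperoxy-3,10,10-trimethyl-7-methylidenecycloundec-3-en-1-yl (2E)-3-{4-[(tert-butyldimethylsilyl)oxy]phenyl}prop-2-enoate, via allylic mesylate 26 (not isolated)
Conditions: MsCl (1.3 equiv), Et3N (2 equiv), Et2O, −40 °C; then anhydrous H2O2 in Et2O (30 equiv), −40 to 0 °C, dark
Reagents that add atoms: methanesulfonyl chloride CS(=O)(=O)Cl (in intermediate 26 only); hydrogen peroxide OO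
Why: Perhydrolysis of the allylic sulfonate is an SN2 displacement by H2O2 at C8 with inversion, which turns the (8R)-mesylate into the (8S)-hydroperoxide.

Step 15
Reactants: 27 (1R,3Z,8S)-8-hydroperoxy-3,10,10-trimethyl-7-methylidenecycloundec-3-en-1-yl (2E)-3-{4-[(tert-butyldimethylsilyl)oxy]phenyl}prop-2-enoate
Product: 28 (1R,3Z,8S)-8-hydroperoxy-3,10,10-trimethyl-7-methylidenecycloundec-3-en-1-yl (2E)-3-(4-hydroxyphenyl)prop-2-enoate
Conditions: Bu4NF (1.2 equiv), AcOH (1.2 equiv), THF, 0 °C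
Reagents that add atoms: none
Why: Acetic-acid-buffered fluoride cleaves the aryl silyl ether quickly while the hydroperoxide, the ester and both stereocentres stay intact.

**Compound list**
1 | but-2-yn-1-ol | CC#CCO | starting material
2 | sodium 2,2-bis(2-methoxyethoxy)-3-methyl-2,5-dihydro-1,2-oxaaluminol-2-uide (cyclic vinylalanate) | CC1=CCO[Al-]1(OCCOC)OCCOC.[Na+] | intermediate (not isolated)
3 | (2Z)-3-iodobut-2-en-1-ol | OC/C=C(/C)I | intermediate
4 | (2R)-2-(chloromethyl)oxirane | ClC[C@H]1CO1 | starting material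
5 | isopropenylmagnesium bromide | CC(=C)[Mg]Br | starting material
6 | (2R)-1-chloro-4-methylpent-4-en-2-ol | ClC[C@H](O)CC(C)=C | intermediate (not isolated)
7 | (2R)-2-(2-methylprop-2-en-1-yl)oxirane | CC(=C)C[C@@H]1CO1 | intermediate
8 | lithium (2E)-3-lithiobut-2-en-1-olate | [Li]OC/C=C(/C)[Li] | intermediate (not isolated)
9 | (2Z,5R)-3,7-dimethylocta-2,7-diene-1,5-diol | OC/C=C(/C)C[C@H](O)CC(C)=C | intermediate
10 | (4R,6Z)-8-bromo-2,6-dimethylocta-1,6-dien-4-ol | BrC/C=C(/C)C[C@H](O)CC(C)=C | intermediate (not isolated)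
11 | {[(4R,6Z)-8-bromo-2,6-dimethylocta-1,6-dien-4-yl]oxy}(triethyl)silane | BrC/C=C(/C)C[C@H](O[Si](CC)(CC)CC)CC(C)=C | intermediate
12 | butane-2,3-dione | CC(=O)C(C)=O | starting material
13 | 3-[(tert-butyldimethylsilyl)oxy]but-3-en-2-one | CC(=O)C(=C)O[Si](C)(C)C(C)(C)C | intermediate
14 | lithium 3-[(tert-butyldimethylsilyl)oxy]buta-1,3-dien-2-olate | [Li]OC(=C)C(=C)O[Si](C)(C)C(C)(C)C | intermediate (not isolated)
15 | (6Z,9R)-2-[(tert-butyldimethylsilyl)oxy]-7,11-dimethyl-9-[(triethylsilyl)oxy]dodeca-1,6,11-trien-3-one | C=C(O[Si](C)(C)C(C)(C)C)C(=O)CC/C=C(/C)C[C@H](O[Si](CC)(CC)CC)CC(C)=C | intermediate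
16 | (1R,3Z)-8-[(tert-butyldimethylsilyl)oxy]-3,10,10-trimethyl-1-[(triethylsilyl)oxy]cycloundec-3-en-7-one (both C8 epimers, C8 left undefined) | O=C1CC/C=C(/C)C[C@H](O[Si](CC)(CC)CC)CC(C)(C)CC1O[Si](C)(C)C(C)(C)C | intermediate
17 | (1R,3Z)-8-[(tert-butyldimethylsilyl)oxy]-3,10,10-trimethyl-7-methylidene-1-[(triethylsilyl)oxy]cycloundec-3-ene (both C8 epimers) | C=C1CC/C=C(/C)C[C@H](O[Si](CC)(CC)CC)CC(C)(C)CC1O[Si](C)(C)C(C)(C)C | intermediate (not isolated)
18 | (1R,3Z)-3,10,10-trimethyl-7-methylidenecycloundec-3-ene-1,8-diol (both C8 epimers) | C=C1CC/C=C(/C)C[C@H](O)CC(C)(C)CC1O | intermediate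
19 | (1R,3Z)-1-hydroxy-3,10,10-trimethyl-7-methylidenecycloundec-3-en-8-one | C=C1CC/C=C(/C)C[C@H](O)CC(C)(C)CC1=O | intermediate
20 | 4-iodophenol | Oc1ccc(I)cc1 | starting material
21 | tert-butyl(4-iodophenoxy)dimethylsilane | CC(C)(C)[Si](C)(C)Oc1ccc(I)cc1 | intermediate
22 | acrylic acid | C=CC(=O)O | starting material
23 | (2E)-3-{4-[(tert-butyldimethylsilyl)oxy]phenyl}prop-2-enoic acid | CC(C)(C)[Si](C)(C)Oc1ccc(/C=C/C(=O)O)cc1 | intermediate
24 | (1R,3Z)-3,10,10-trimethyl-7-methylidene-8-oxocycloundec-3-en-1-yl (2E)-3-{4-[(tert-butyldimethylsilyl)oxy]phenyl}prop-2-enoate | C=C1CC/C=C(/C)C[C@H](OC(=O)/C=C/c2ccc(O[Si](C)(C)C(C)(C)C)cc2)CC(C)(C)CC1=O | intermediate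
25 | (1R,3Z,8R)-8-hydroxy-3,10,10-trimethyl-7-methylidenecycloundec-3-en-1-yl (2E)-3-{4-[(tert-butyldimethylsilyl)oxy]phenyl}prop-2-enoate | C=C1CC/C=C(/C)C[C@H](OC(=O)/C=C/c2ccc(O[Si](C)(C)C(C)(C)C)cc2)CC(C)(C)C[C@H]1O | intermediate
26 | (1R,3Z,8R)-8-(methanesulfonyloxy)-3,10,10-trimethyl-7-methylidenecycloundec-3-en-1-yl (2E)-3-{4-[(tert-butyldimethylsilyl)oxy]phenyl}prop-2-enoate | C=C1CC/C=C(/C)C[C@H](OC(=O)/C=C/c2ccc(O[Si](C)(C)C(C)(C)C)cc2)CC(C)(C)C[C@H]1OS(C)(=O)=O | intermediate (not isolated)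
27 | (1R,3Z,8S)-8-hydroperoxy-3,10,10-trimethyl-7-methylidenecycloundec-3-en-1-yl (2E)-3-{4-[(tert-butyldimethylsilyl)oxy]phenyl}prop-2-enoate | C=C1CC/C=C(/C)C[C@H](OC(=O)/C=C/c2ccc(O[Si](C)(C)C(C)(C)C)cc2)CC(C)(C)C[C@@H]1OO | intermediate
28 | (1R,3Z,8S)-8-hydroperoxy-3,10,10-trimethyl-7-methylidenecycloundec-3-en-1-yl (2E)-3-(4-hydroxyphenyl)prop-2-enoate | C=C1CC/C=C(/C)C[C@H](OC(=O)/C=C/c2ccc(O)cc2)CC(C)(C)C[C@@H]1OO | target

**Step count and risks**

Total steps: 15. Longest linear sequence: 11 steps (steps 1, 3, 4, 6, 7, 8, 9, 12, 13, 14, 15; 1 → 3 → 9 → 11 → 15 → 16 → 18 → 19 → 24 → 25 → 27 → 28).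

Three steps most likely to fail:

Step 7 (radical macrocyclisation). The C10 radical can instead add 6-endo to the C3=C4 olefin, be reduced, or give oligomers. The fallback sets out from 9 and comes back at 16, making the radical step intermolecular and closing the ring by enolate alkylation. Diol 9 is bis-silylated (Et3SiCl, imidazole) to (2Z,5R)-3,7-dimethyl-1,5-bis(triethylsilyloxy)octa-2,7-diene F1. F1 is coupled with 13 (4 equiv; Fe(acac)3, PhSiH3, EtOH/HOCH2CH2OH, 60 °C), where the high acceptor concentration outruns the side reactions, to give the open-chain methyl ketone F2. Ph3PBr2 (CH2Cl2, 0 °C) converts the primary allylic silyl ether into the allylic bromide F3. KN(SiMe3)2 (THF, −78 to 0 °C, 1 mM) forms the methyl-side enolate, which closes the ring by intramolecular SN2 alkylation to give 16.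

Step 14 (mesylate to hydroperoxide). The risks are SN2′ attack, ionisation with loss of configuration, and elimination. The fallback sets out from 25 and comes back at 27, replacing neutral H2O2 by a protected peroxide anion. The mesylate is made as before and displaced with the caesium salt of 2-methoxypropan-2-yl hydroperoxide (CsOH, DMF, 0 °C), a much stronger nucleophile, to give with inversion the peroxyketal F4. AcOH/THF/H2O (rt) then frees the hydroperoxide to give 27.

Step 6 (dienolate alkylation). The risks are Michael addition of dienolate 14 to the enone product and over-alkylation. The fallback sets out from 11 and comes back at 18, building the acceptor from an amide instead. Bromide 11 alkylates the lithium enolate of N-methoxy-N-methylacetamide (LiN(iPr)2, THF, −78 °C) to give the Weinreb amide F5. 1-(Methoxymethoxy)vinyllithium (from methoxymethyl vinyl ether and t-BuLi) adds to give the 2-(methoxymethoxy) enone F6. The conditions of step 7 then give the macrocyclic α-(methoxymethoxy) ketone F7. Ph3P=CH2 gives the methylidene compound F8. HCl in MeOH removes the acetal and the silyl ether to give 18.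

**Further compounds**
F1 | step 7 | (2Z,5R)-3,7-dimethyl-1,5-bis(triethylsilyloxy)octa-2,7-diene | CC[Si](CC)(CC)OC/C=C(/C)C[C@H](O[Si](CC)(CC)CC)CC(C)=C
F2 | step 7 | (7R,9Z)-3-(tert-butyldimethylsilyloxy)-5,5,9-trimethyl-7,11-bis(triethylsilyloxy)undec-9-en-2-one (both C3 epimers) | CC[Si](CC)(CC)OC/C=C(/C)C[C@H](O[Si](CC)(CC)CC)CC(C)(C)CC(O[Si](C)(C)C(C)(C)C)C(C)=O
F3 | step 7 | (7R,9Z)-11-bromo-3-(tert-butyldimethylsilyloxy)-5,5,9-trimethyl-7-(triethylsilyloxy)undec-9-en-2-one (both C3 epimers) | BrC/C=C(/C)C[C@H](O[Si](CC)(CC)CC)CC(C)(C)CC(O[Si](C)(C)C(C)(C)C)C(C)=O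
F4 | step 14 | (1R,3Z,8S)-8-[(2-methoxypropan-2-yl)peroxy]-3,10,10-trimethyl-7-methylidenecycloundec-3-en-1-yl (2E)-3-{4-[(tert-butyldimethylsilyl)oxy]phenyl}prop-2-enoate | C=C1CC/C=C(/C)C[C@H](OC(=O)/C=C/c2ccc(O[Si](C)(C)C(C)(C)C)cc2)CC(C)(C)C[C@@H]1OOC(C)(C)OC
F5 | step 6 | (4Z,7R)-N-methoxy-N,5,9-trimethyl-7-(triethylsilyloxy)deca-4,9-dienamide | CON(C)C(=O)CC/C=C(/C)C[C@H](O[Si](CC)(CC)CC)CC(C)=C
F6 | step 6 | (6Z,9R)-2-(methoxymethoxy)-7,11-dimethyl-9-(triethylsilyloxy)dodeca-1,6,11-trien-3-one | C=C(OCOC)C(=O)CC/C=C(/C)C[C@H](O[Si](CC)(CC)CC)CC(C)=C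
F7 | step 6 | (1R,3Z)-8-(methoxymethoxy)-3,10,10-trimethyl-1-(triethylsilyloxy)cycloundec-3-en-7-one (both C8 epimers) | O=C1CC/C=C(/C)C[C@H](O[Si](CC)(CC)CC)CC(C)(C)CC1OCOC
F8 | step 6 | (1R,3Z)-8-(methoxymethoxy)-3,10,10-trimethyl-7-methylidene-1-(triethylsilyloxy)cycloundec-3-ene (both C8 epimers) | C=C1CC/C=C(/C)C[C@H](O[Si](CC)(CC)CC)CC(C)(C)CC1OCOC
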